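## Retrosynthetic overview

1. Target ⇒ tricyclic triflate diacid + pent-1-yne: both (Z)-butylidene lactones (and the C3–C3a bond of unit A) are made in the last flask by ester acidolysis, Sonogashira coupling and two 5-exo-dig lactonisations.
2. Ring B alkene ⇒ ring B ketone (Luche reduction, Burgess dehydration); the ketone is the chromophore and chelating handle of the cycloaddition.
3. Cyclobutane ⇒ crossed enone + diene [2+2] photocycloaddition under a chiral Lewis acid, between a 3-pentynyl-2-(tert-butoxycarbonyl)cyclohexenone (ring B) and a cyclohexadienyl triflate (ring A); all four stereocentres are set here.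
4. Both partners ⇒ tert-butyl 6-oxocyclohex-1-ene-1-carboxylate ⇒ tert-butyl 2-oxocyclohexane-1-carboxylate.
5. Order of rings: carbocycles A and B come with the starting material, the cyclobutane is third, lactones A and B are closed together at the end.

Assumption 1: tert-butyl 2-oxocyclohexane-1-carboxylate and pent-1-yne are taken as catalogue materials; the tert-butyl ester is chosen so that both esters fall to acid in the last step.

Assumption 2: the facial sense of the chiral Sc(OTf)3/pybox catalyst in step 4 cannot be derived from first principles; the route is written with whichever enantiomer of the ligand gives cycloadduct 11.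

Numbering of the tricyclic compounds: tricyclo[6.4.0.0^2,7]dodecane. Cyclobutane = C1, C2, C7, C8; ring A = C8–C12 and C1; ring B = C2–C7. In ligustilide numbering C1 = C7, C8 = C6, C11 = C3a, C12 = C7a of unit A (the butenolide half), and C2 = C3a′, C7 = C7a′, C5 = C6′, C6 = C7′ of unit B.

## Route

Step 1
Reactants: 1 tert-butyl 2-oxocyclohexane-1-carboxylate
Product: 4 tert-butyl 6-oxocyclohex-1-ene-1-carboxylate, via α-phenylselanyl keto ester 2 (not isolated), via selenoxide 3 (not isolated)
Conditions: PhSeCl, pyridine, CH2Cl2, 0 °C; then 30% H2O2, 0 °C → rt; crude 4 used at once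
Reagents that add atoms: none
Why: Reich α-selenenylation of the β-keto ester followed by selenoxide syn-elimination, which can only take a C6 hydrogen and therefore gives the 2-alkoxycarbonyl enone; no stereocentre is formed.

Step 2
Reactants: 4 tert-butyl 6-oxocyclohex-1-ene-1-carboxylate
Product: 5 tert-butyl 2-{[(trifluoromethyl)sulfonyl]oxy}cyclohexa-1,5-diene-1-carboxylate
Conditions: Tf2O, 2,6-di-tert-butyl-4-methylpyridine, CH2Cl2, −78 → 0 °C
Reagents that add atoms: trifluoromethanesulfonic anhydride, O=S(=O)(OS(=O)(=O)C(F)(F)F)C(F)(F)F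
Why: Stang enol triflation, in which O-sulfonylation of the enone carbonyl and loss of the γ-proton (C3–H) give the through-conjugated 1,3-dienyl triflate, as 4-en-3-one steroids give 3,5-dienyl triflates under the same conditions; no stereocentre is formed.

Step 3
Reactants: 4 tert-butyl 6-oxocyclohex-1-ene-1-carboxylate; 6 pent-1-yne
Product: 10 tert-butyl 6-oxo-2-(pent-1-yn-1-yl)cyclohex-1-ene-1-carboxylate, via dimethylaluminium enolate 7 (not isolated), via trans α-phenylselanyl keto ester 8 (not isolated), via selenoxide 9 (not isolated)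
Conditions: 6, AlMe3, Et3N (10 mol%), toluene, 60 °C; then 4, −40 → 0 °C; then PhSeCl, −78 °C; then aq. NH4Cl, 30% H2O2, CH2Cl2, 0 °C → rt
Reagents that add atoms: none
Why: Hooz-type 1,4-addition of the dimethylaluminium acetylide to the chelating alkylidene β-keto ester (alkynyl transfer through the s-cis ester carbonyl), Reich selenenylation of the enolate anti to the new alkynyl group and selenoxide syn-elimination through the only β-hydrogen (C2–H) restore the enone, so the transient stereocentres disappear again.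

Step 4
Reactants: 10 tert-butyl 6-oxo-2-(pent-1-yn-1-yl)cyclohex-1-ene-1-carboxylate; 5 tert-butyl 2-{[(trifluoromethyl)sulfonyl]oxy}cyclohexa-1,5-diene-1-carboxylate
Product: 11 di-tert-butyl (1R,2S,7S,8S)-6-oxo-2-(pent-1-yn-1-yl)-11-{[(trifluoromethyl)sulfonyl]oxy}tricyclo[6.4.0.0^2,7]dodec-11-ene-7,12-dicarboxylate (cis-anti-cis: rings A and B on opposite faces of the cyclobutane)
Conditions: Sc(OTf)3 (10 mol%), t-Bu-pybox (12 mol%, the enantiomer that gives ketone 11), Ru(bpy)3(PF6)2 (2 mol%), 5 (3 equiv), i-PrOAc/MeCN 3:1, blue LEDs (455 nm), 0 °C, degassed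
Reagents that add atoms: none
Why: Proposed new method: the β-keto ester enone 10 chelates trivalent scandium through its two carbonyl oxygens, which is expected to lower its triplet energy below that of Ru(bpy)3(PF6)2 (about 46 kcal/mol) so that only the bound enone is sensitised while diene 5 (triplet above 50 kcal/mol, weakly Lewis basic) stays in the ground state; the enone triplet then adds across the unhindered C5=C6 bond of 5 in the head-to-tail sense of classical enone–alkene photocycloadditions (first bond from the enone α-carbon to the diene terminus, leaving a tertiary propargylic and a dienoate-stabilised allylic radical that close to the four-membered ring), the two six-membered rings end up anti (the usual cis-anti-cis outcome), and the pybox-shielded chelate delivers one enantiomer, so C1, C2, C7 and C8 are all set here; closest known reaction type: chiral Lewis-acid-catalysed, triplet-sensitised enantioselective [2+2] photocycloaddition of chelating enones (2′-hydroxychalcones) with 1,3-dienes.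

Step 5
Reactants: 11 di-tert-butyl (1R,2S,7S,8S)-6-oxo-2-(pent-1-yn-1-yl)-11-{[(trifluoromethyl)sulfonyl]oxy}tricyclo[6.4.0.0^2,7]dodec-11-ene-7,12-dicarboxylate
Product: 12 di-tert-butyl (1R,2S,6RS,7S,8S)-6-hydroxy-2-(pent-1-yn-1-yl)-11-{[(trifluoromethyl)sulfonyl]oxy}tricyclo[6.4.0.0^2,7]dodec-11-ene-7,12-dicarboxylate (mixture of C6 epimers)
Conditions: NaBH4, CeCl3·7H2O, MeOH/THF, −78 → −20 °C
Reagents that add atoms: none
Why: Luche reduction, which reduces only the ring B ketone (tert-butyl esters, vinyl triflate and alkyne are inert at low temperature); the new carbinol centre is not controlled and need not be, because it is erased in step 6.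

Step 6
Reactants: 12 di-tert-butyl (1R,2S,6RS,7S,8S)-6-hydroxy-2-(pent-1-yn-1-yl)-11-{[(trifluoromethyl)sulfonyl]oxy}tricyclo[6.4.0.0^2,7]dodec-11-ene-7,12-dicarboxylate
Product: 14 di-tert-butyl (1R,2S,7S,8S)-2-(pent-1-yn-1-yl)-11-{[(trifluoromethyl)sulfonyl]oxy}tricyclo[6.4.0.0^2,7]dodeca-5,11-diene-7,12-dicarboxylate, via sulfamate ester 13 (not isolated)
Conditions: Burgess reagent, toluene, 70 °C
Reagents that add atoms: none
Why: Burgess dehydration, in which the sulfamate ester undergoes thermal syn-elimination through a C5 hydrogen (the only β-hydrogens, since C7 is quaternary) while the ester on C7 disfavours any cationic 1,2-shift of the cyclobutane; no stereocentre is created or touched.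

Step 7 (key step)
Reactants: 14 di-tert-butyl (1R,2S,7S,8S)-2-(pent-1-yn-1-yl)-11-{[(trifluoromethyl)sulfonyl]oxy}tricyclo[6.4.0.0^2,7]dodeca-5,11-diene-7,12-dicarboxylate; 6 pent-1-yne
Product: 17 (3Z,3′Z,6S,7R,3a′R,7a′S)-6.7a′,7.3a′-diligustilide (target), via triflate diacid 15 (not isolated), via bis(pentynyl) diacid 16 (not isolated)
Conditions: TFA/CH2Cl2 1:2, 0 °C → rt, evaporate; then 6 (3 equiv), PdCl2(PPh3)2 (5 mol%), CuI (10 mol%), Et3N, MeCN, rt → 50 °C
Reagents that add atoms: none
Why: Proposed new method: TFA removes both tert-butyl esters by acidolysis without touching the vinyl triflate, the liberated β-triflyloxy acrylic acid undergoes Sonogashira coupling with 6, and both the resulting (Z)-2-en-4-ynoic acid and the cis 4-alkynoic acid on the cyclobutane cyclise 5-exo-dig under the same PdCl2(PPh3)2/CuI/Et3N system by anti-oxymetalation and protodemetalation, which closes both lactone rings in one flask and fixes both exocyclic alkenes as Z (also the thermodynamic isomers) while the four stereocentres are untouched; closest known reaction type: tandem Sonogashira coupling/5-exo-dig lactonisation of (Z)-3-iodoalk-2-enoic and 2-iodobenzoic acids to (Z)-γ-ylidene butenolides and phthalides.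

## Compound list

1 | tert-butyl 2-oxocyclohexane-1-carboxylate | CC(C)(C)OC(=O)C1CCCCC1=O | starting material
2 | tert-butyl 2-oxo-1-(phenylselanyl)cyclohexane-1-carboxylate (racemic, not isolated) | CC(C)(C)OC(=O)C1([Se]c2ccccc2)CCCCC1=O | intermediate
3 | tert-butyl 2-oxo-1-(phenylseleninyl)cyclohexane-1-carboxylate (not isolated) | CC(C)(C)OC(=O)C1([Se](=O)c2ccccc2)CCCCC1=O | intermediate
4 | tert-butyl 6-oxocyclohex-1-ene-1-carboxylate | CC(C)(C)OC(=O)C1=CCCCC1=O | intermediate
5 | tert-butyl 2-{[(trifluoromethyl)sulfonyl]oxy}cyclohexa-1,5-diene-1-carboxylate | CC(C)(C)OC(=O)C1=C(OS(=O)(=O)C(F)(F)F)CCC=C1 | intermediate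
6 | pent-1-yne | CCCC#C | starting material
7 | tert-butyl 2-[(dimethylalumanyl)oxy]-6-(pent-1-yn-1-yl)cyclohex-1-ene-1-carboxylate (racemic, not isolated) | CCCC#CC1CCCC(O[Al](C)C)=C1C(=O)OC(C)(C)C | intermediate
8 | tert-butyl 2-oxo-6-(pent-1-yn-1-yl)-1-(phenylselanyl)cyclohexane-1-carboxylate, Se trans to the alkynyl group (racemic, one enantiomer drawn, not isolated) | CC(C)(C)OC(=O)[C@@]1([Se]c2ccccc2)C(=O)CCC[C@H]1C#CCCC | intermediate
9 | selenoxide of 8 (not isolated) | CC(C)(C)OC(=O)[C@@]1([Se](=O)c2ccccc2)C(=O)CCC[C@H]1C#CCCC | intermediate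
10 | tert-butyl 6-oxo-2-(pent-1-yn-1-yl)cyclohex-1-ene-1-carboxylate | CC(C)(C)OC(=O)C1=C(C#CCCC)CCCC1=O | intermediate
11 | di-tert-butyl (1R,2S,7S,8S)-6-oxo-2-(pent-1-yn-1-yl)-11-{[(trifluoromethyl)sulfonyl]oxy}tricyclo[6.4.0.0^2,7]dodec-11-ene-7,12-dicarboxylate | CC(C)(C)OC(=O)C2=C(OS(=O)(=O)C(F)(F)F)CC[C@H]1[C@@H]2[C@]2(C#CCCC)CCCC(=O)[C@]12C(=O)OC(C)(C)C | intermediate
12 | di-tert-butyl (1R,2S,6RS,7S,8S)-6-hydroxy-2-(pent-1-yn-1-yl)-11-{[(trifluoromethyl)sulfonyl]oxy}tricyclo[6.4.0.0^2,7]dodec-11-ene-7,12-dicarboxylate | CC(C)(C)OC(=O)C2=C(OS(=O)(=O)C(F)(F)F)CC[C@H]1[C@@H]2[C@]2(C#CCCC)CCCC(O)[C@]12C(=O)OC(C)(C)C | intermediate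
13 | triethylammonium salt of the 6-O-[N-(methoxycarbonyl)sulfamoyl] derivative of 12 (not isolated) | CC(C)(C)OC(=O)C2=C(OS(=O)(=O)C(F)(F)F)CC[C@H]1[C@@H]2[C@]2(C#CCCC)CCCC(OS(=O)(=O)[N-]C(=O)OC)[C@]12C(=O)OC(C)(C)C.CC[NH+](CC)CC | intermediate
14 | di-tert-butyl (1R,2S,7S,8S)-2-(pent-1-yn-1-yl)-11-{[(trifluoromethyl)sulfonyl]oxy}tricyclo[6.4.0.0^2,7]dodeca-5,11-diene-7,12-dicarboxylate | CC(C)(C)OC(=O)C2=C(OS(=O)(=O)C(F)(F)F)CC[C@H]1[C@@H]2[C@]2(C#CCCC)CCC=C[C@]12C(=O)OC(C)(C)C | intermediate
15 | (1R,2S,7S,8S)-2-(pent-1-yn-1-yl)-11-{[(trifluoromethyl)sulfonyl]oxy}tricyclo[6.4.0.0^2,7]dodeca-5,11-diene-7,12-dicarboxylic acid (not isolated) | OC(=O)C2=C(OS(=O)(=O)C(F)(F)F)CC[C@H]1[C@@H]2[C@]2(C#CCCC)CCC=C[C@]12C(=O)O | intermediate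
16 | (1R,2S,7S,8S)-2,11-di(pent-1-yn-1-yl)tricyclo[6.4.0.0^2,7]dodeca-5,11-diene-7,12-dicarboxylic acid (not isolated) | OC(=O)C2=C(C#CCCC)CC[C@H]1[C@@H]2[C@]2(C#CCCC)CCC=C[C@]12C(=O)O | intermediate
17 | (3Z,3′Z,6S,7R,3a′R,7a′S)-6.7a′,7.3a′-diligustilide: (Z)-butylidene butenolide on C11=C12 (carbonyl on C12), (Z)-butylidene γ-lactone from C7 (carbonyl) to C2, C5=C6 alkene; (1R,2R,7S,8S) in the tricyclic numbering, the C2 descriptor differing from 16 only through CIP priorities | CCC/C=C1\OC(=O)C2=C1CC[C@H]1[C@@H]2[C@]23CCC=C[C@]12C(=O)O/C3=C\CCC | target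

## Summary

Total step count: 7.
Longest linear sequence: 6 (steps 1, 3, 4, 5, 6, 7; step 2 is the one-step branch to 5).

Three steps most likely to fail:

Step 4 (crossed photocycloaddition). The risks are triplet energy transfer to the diene, head-to-head instead of head-to-tail addition, syn ring fusion and low enantioselectivity. Fallback, setting out from 10 (with 5) and coming back at 11: drop asymmetric catalysis and resolve instead. Irradiate 10 with 5 (5 equiv) directly at 366 nm in CH2Cl2 at −40 °C without Lewis acid or sensitiser. This gives the racemic cis-anti-cis head-to-tail cycloadduct, i.e. 11 together with its mirror image, the enantiomeric keto triflate F1. The two are separated by preparative chromatography on a chiral stationary phase and 11 enters step 5. This fallback secures enantiopurity only; it does not correct a wrong regiochemistry.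

Step 7 (one-flask acidolysis, coupling and double lactonisation). The risks are instability of the free β-triflyloxy acid, sluggish coupling at the tetrasubstituted triflate and 6-endo closure in unit A. Fallback, setting out from 14 and coming back at 16: uncouple the three events. Sonogashira coupling of 14 with 6 (PdCl2(PPh3)2, CuI, i-Pr2NH, THF) on the intact diester gives the di-tert-butyl bis(pentynyl) diester F2. TFA/CH2Cl2 then liberates diacid 16, which is isolated and cyclised with Ag2CO3 (10 mol%) in DMF at rt to 17; monovalent silver is the most 5-exo-selective promoter for both 2-en-4-ynoic and 4-alkynoic acids.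

Step 3 (alkynylalane 1,4-addition and selenoxide elimination). The risks are 1,2-addition or dienolisation of the labile enone 4, selenenylation on the wrong face so that no syn hydrogen is available, and PhSeCl addition to the alkyne. Fallback, setting out from 4 and coming back at 10: introduce the alkyne by cross-coupling instead of conjugate addition. Nucleophilic epoxidation of 4 (t-BuOOH, DBU, CH2Cl2) gives the epoxy ketone F3. Isomerisation of the α,β-epoxy ketone with Pd(PPh3)4 and 1,2-bis(diphenylphosphino)ethane in toluene at 80 °C gives the 2-(tert-butoxycarbonyl)cyclohexane-1,3-dione enol F4. Tf2O/i-Pr2NEt gives the vinylogous acyl triflate F5, and Sonogashira coupling of F5 with 6 (PdCl2(PPh3)2, CuI, Et3N, THF) returns 10.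

## Further compounds

F1 | step 4 | di-tert-butyl (1S,2R,7R,8R)-6-oxo-2-(pent-1-yn-1-yl)-11-{[(trifluoromethyl)sulfonyl]oxy}tricyclo[6.4.0.0^2,7]dodec-11-ene-7,12-dicarboxylate (enantiomer of 11) | CC(C)(C)OC(=O)C2=C(OS(=O)(=O)C(F)(F)F)CC[C@@H]1[C@H]2[C@@]2(C#CCCC)CCCC(=O)[C@@]12C(=O)OC(C)(C)C
F2 | step 7 | di-tert-butyl (1R,2S,7S,8S)-2,11-di(pent-1-yn-1-yl)tricyclo[6.4.0.0^2,7]dodeca-5,11-diene-7,12-dicarboxylate | CC(C)(C)OC(=O)C2=C(C#CCCC)CC[C@H]1[C@@H]2[C@]2(C#CCCC)CCC=C[C@]12C(=O)OC(C)(C)C
F3 | step 3 | tert-butyl 2-oxo-7-oxabicyclo[4.1.0]heptane-1-carboxylate (racemic) | CC(C)(C)OC(=O)C12OC1CCCC2=O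
F4 | step 3 | tert-butyl 2-hydroxy-6-oxocyclohex-1-ene-1-carboxylate | CC(C)(C)OC(=O)C1=C(O)CCCC1=O
F5 | step 3 | tert-butyl 6-oxo-2-{[(trifluoromethyl)sulfonyl]oxy}cyclohex-1-ene-1-carboxylate | CC(C)(C)OC(=O)C1=C(OS(=O)(=O)C(F)(F)F)CCCC1=O
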